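(The runs were computed from invented constants.)

The blue run is the neighbour to reckon from: the amber flask holds less starting material and less catalyst at the same partner, and the question is how fast each molecule of starting material turns there compared with blue.

| flask | starting material | partner | free catalyst | time |
|---|---|---|---|---|
| blue | 0.500 M | 0.600 M | 0.00250 M |  |
| green | 0.300 M | 0.400 M | 0.00250 M |  |
| teal | 0.500 M | 0.600 M | 0.00750 M |  |
| amber | 0.170 M | 0.600 M | 0.00130 M | 5.8 h |

| run | time / h | [product] / M |
|---|---|---|
| blue run | 0.97 | 0.166 |
| blue run | 1.9 | 0.261 |
| blue run | 2.9 | 0.317 |
| blue run | 3.9 | 0.367 |
| blue run | 4.8 | 0.384 |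
| blue run | 5.8 | 0.401 |
| green run | 0.97 | 0.098 |
| green run | 1.9 | 0.149 |
| green run | 2.9 | 0.190 |
| green run | 3.9 | 0.215 |
| green run | 4.8 | 0.229 |
| green run | 5.8 | 0.239 |
| teal run | 0.97 | 0.366 |
| teal run | 1.9 | 0.453 |
| teal run | 2.9 | 0.475 |
| teal run | 3.9 | 0.486 |
| teal run | 4.8 | 0.493 |
| teal run | 5.8 | 0.493 |

(each reading ± 0.003 M)

1. apparent order in [free catalyst] of the starting rate, round the charge of the blue run (the rate where two percent of its starting material have turned into product)
2. the green run starts with 0.200 M less of starting material and of partner than the blue run, and with no product. Compared where both hold the same amount of starting material, once fifteen percent of what the green run was charged with has turned into product, is the green run faster, slower or alike (within a tenth)?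
3. product in the amber run at 5.8 h, as a share of the starting material charged

- Overall: starting material + partner -> product, with free catalyst as catalyst.
- Constant volume, constant temperature.
- Bound and free are read together.
- "The second partner" is partner.
- An order is taken over about fifteen percent of the charge, up and down.

Here S, R and C are starting material, partner and free catalyst. What follows is my own reckoning.

1. Over the first reading, ln(S₀/S)/t gives 0.416 h⁻¹ in blue and 1.36 h⁻¹ in teal. Their ratio is 3.26, more than the catalyst ratio of 3.00. That reading suggests a fixed amount z of catalyst that never works, z = 0.291 mM. The local order in C is then 1.13.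

2. At the first reading, green has made 0.590 of blue's product, at 0.667 of its partner. Green differs from blue in both S and R, so I assume first order in R, where the forecast takes about zero. The order in S is then 0.238.

3. Dividing rate per molecule of S in one flask by that in blue removes time. This is the turnover factor g, the starting rate per molecule of starting material over blue's. For amber, g = 1.04.

4. Near equal S, green's first slope is 0.101 M h⁻¹ and blue's chord is 0.0782 M h⁻¹, so green reads faster by a factor of 1.29. The gap of 1.45 h gives a fall of 0.176 h⁻¹. Blue's constant at zero time is then 0.453 h⁻¹.

5. Amber's exposure to 5.8 h is 3.63 h. So ln(S₀/S) = 1.71, a share of 81.9%.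

6. The weak link is that this clock leaves out partner used up in making product. Amber's estimated mean drain is 11.6% of its partner charge, so the exponent becomes 1.51. The committed share is 77.9%.

The forecast gives 1.1, faster and 54%, on the ground that “The apparent k falls with time rather than with conversion, which points to catalyst dying”. For amber it takes 0.21 to 0.23 /h against blue's 0.45 /h, where my reckoning puts g at 1.04.

The flask gives 1.3, faster and 85.0%.

    free catalyst + starting material ⇌ catalyst-substrate complex, settled at all times (7.210 M⁻¹)
    catalyst-substrate complex + partner → product + free catalyst + by-product (238.7 M⁻¹ h⁻¹)
    partner → lost reagent (0.1044 h⁻¹)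
    free catalyst + impurity → spent catalyst

With K₁ the constant of the first equilibrium, catalyst-substrate complex stands to free catalyst as K₁S, which is 3.60 at blue's charge, so the complex is the resting state there, and 1.23 at amber's charge. Amber's g of 1.04 stands beside 85.0% for amber and a reading of 80.2% for blue at 5.8 h. Green's factor is 0.984, which turns blue's 1.77 h to half conversion into 1.80 h, and the green run took 1.83 h.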